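**Plan**

- The target is (S)-N-formyltortuosamine: a 5,6,7,8-tetrahydroquinoline whose only stereocenter is the quaternary C6 (aryl, aminoethyl chain, C5, C7). The retrosynthesis cuts N–CHO first, then takes C7H2 back to C7=O, then opens the carbocycle across C5–C6 and C8–C8a, and last cuts the C6–chain bond.
- Enabling feature: a ketone at C7 lies between C6 (also benzylic to the dimethoxyphenyl ring) and C8, so both neighbours are enolate carbons (a 1,3-dinucleophile). The pyridine supplies C5 as its 3-CH2Br group and C8a as its 2-Cl carbon (a 1,3-dielectrophile).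
- Forward: the chain is joined to the arylacetone, a one-flask [3+3] annulation closes the carbocycle onto the intact pyridine, a Wolff–Kishner reduction removes the C7 oxygen (and the Boc group), and the amine is formylated.
- Stereochemistry: C6 is set in the alkylation half of the annulation by a chiral quaternary ammonium phase-transfer catalyst. It is quaternary from then on and no later step can scramble it.

Key step: step 2

Assumption (chemistry): the sense of induction of the phase-transfer catalyst on this acyclic enolate cannot be predicted with certainty; both antipodes of the catalyst are accessible, and the one that should give (R)-5 is the one meant.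

**Step 1**
Reactants: 1 1-(3,4-dimethoxyphenyl)propan-2-one; 2 tert-butyl (2-bromoethyl)(methyl)carbamate
Product: 3 tert-butyl N-[3-(3,4-dimethoxyphenyl)-4-oxopentyl]-N-methylcarbamate (racemic)
Conditions: NaH, DMF, 0 °C; then 2, NaI (cat.), 0 °C to rt
Reagents that add atoms: none
Why: Enolate alkylation: NaH removes the doubly activated benzylic α-hydrogen of 1 and the aryl-conjugated enolate displaces the primary bromide of 2 at carbon (SN2), the new stereocenter being left racemic on purpose because step 2 passes through its planar enolate.

**Step 2**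
Reactants: 3 tert-butyl N-[3-(3,4-dimethoxyphenyl)-4-oxopentyl]-N-methylcarbamate; 4 3-(bromomethyl)-2-chloropyridine
Product: 6 tert-butyl N-{2-[(6R)-6-(3,4-dimethoxyphenyl)-7-oxo-5,6,7,8-tetrahydroquinolin-6-yl]ethyl}-N-methylcarbamate, via alkylated ketone 5 (not isolated)
Conditions: chiral C2-symmetric N-spiro bis(binaphthyl)ammonium bromide with 3,4,5-trifluorophenyl groups (2 mol%), 45% aq KOH, toluene, −20 °C, argon; aqueous phase drawn off; then Pd(OAc)2 (5 mol%), XPhos (10 mol%), K3PO4, toluene, 90 °C, same flask
Reagents that add atoms: none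
Why: Proposed new method: the acyclic methyl ketone 3 is asked to behave like a 2-arylcyclohexanone in a chiral phase-transfer benzylation and the product is arylated in the same flask, which amounts to a [3+3] annulation of a ketone α,α'-dinucleophile (C6, C8) with the pyridine 3-CH2Br/2-Cl dielectrophile (C5, C8a); the closest known reaction types are the phase-transfer alkylation of 2-aryl cycloalkanones to α-quaternary ketones and the intramolecular palladium-catalysed α-arylation of methyl ketones that gives 2-tetralones. Mechanism: hydroxide at the interface removes the benzylic C6–H (more acidic than the methyl C8–H by several pK units), the enolate enters toluene as a tight ion pair with the chiral ammonium cation and displaces bromide from 4 in an SN2 step (C5–C6), and after the aqueous phase is removed zerovalent palladium inserts into the C2–Cl bond, phosphate generates the only enolate still possible (toward C8) and reductive elimination from the C-bound palladium enolate forms C8–C8a. The carbocycle closes in this reductive elimination from a seven-membered palladacycle, formally a 6-exo attack of the enolate carbon C8 on C8a. The C6 stereocenter is set in the alkylation under catalyst control: the enolate should prefer the Z geometry (aryl syn to O−, side chain syn to methyl, which avoids an aryl/methyl clash and is the geometry that a cyclohexanone ring enforces), so the catalyst meets the same aryl/oxygen edge as in the cyclic precedent and shields one face, and once quaternary C6 cannot epimerize. The step needs alkylation at C6 and not C8 (secured by acidity under equilibrating conditions), C- and not O-bond formation in the ring closure (secured by using palladium and not an SNAr reaction, hence chloride and not fluoride at C2), and reaction at C2 and not C4 of the pyridine (secured by the position of the halogen).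

**Step 3**
Reactants: 6 tert-butyl N-{2-[(6R)-6-(3,4-dimethoxyphenyl)-7-oxo-5,6,7,8-tetrahydroquinolin-6-yl]ethyl}-N-methylcarbamate
Product: 8 2-[(6S)-6-(3,4-dimethoxyphenyl)-5,6,7,8-tetrahydroquinolin-6-yl]-N-methylethan-1-amine (tortuosamine), via hydrazone 7 (not isolated)
Conditions: N2H4·H2O, diethylene glycol, 130 °C; then KOH, 200 °C, water distilled off
Reagents that add atoms: hydrazine, NN (its nitrogen atoms stand only in 7 and leave as N2; 8 gains hydrogen only)
Why: Wolff–Kishner reduction in the Huang-Minlon manner: the only carbonyl group condenses with hydrazine and the hydrazone anion loses N2 to leave C7 as CH2, while hot KOH/hydrazine in glycol (a classical carbamate cleavage) should also remove the Boc group, and the quaternary C6 is not touched (its descriptor changes from R to S only because the priorities change).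

**Step 4**
Reactants: 8 2-[(6S)-6-(3,4-dimethoxyphenyl)-5,6,7,8-tetrahydroquinolin-6-yl]-N-methylethan-1-amine
Product: 9 N-{2-[(6S)-6-(3,4-dimethoxyphenyl)-5,6,7,8-tetrahydroquinolin-6-yl]ethyl}-N-methylformamide
Conditions: HCO2Et (neat), 60 °C, sealed tube
Reagents that add atoms: ethyl formate, CCOC=O
Why: N-formylation by aminolysis of a formate ester by the secondary amine; the pyridine nitrogen gives no stable acyl derivative and C6 is remote from the reaction.

**Compound list**

1 | 1-(3,4-dimethoxyphenyl)propan-2-one | COc1ccc(CC(C)=O)cc1OC | starting material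
2 | tert-butyl (2-bromoethyl)(methyl)carbamate | CN(CCBr)C(=O)OC(C)(C)C | starting material
3 | tert-butyl N-[3-(3,4-dimethoxyphenyl)-4-oxopentyl]-N-methylcarbamate (racemic) | COc1ccc(C(CCN(C)C(=O)OC(C)(C)C)C(C)=O)cc1OC | intermediate
4 | 3-(bromomethyl)-2-chloropyridine | Clc1ncccc1CBr | starting material
5 | tert-butyl N-[(3R)-3-[(2-chloropyridin-3-yl)methyl]-3-(3,4-dimethoxyphenyl)-4-oxopentyl]-N-methylcarbamate (formed in the flask, not isolated) | COc1ccc([C@@](Cc2cccnc2Cl)(CCN(C)C(=O)OC(C)(C)C)C(C)=O)cc1OC | intermediate
6 | tert-butyl N-{2-[(6R)-6-(3,4-dimethoxyphenyl)-7-oxo-5,6,7,8-tetrahydroquinolin-6-yl]ethyl}-N-methylcarbamate | COc1ccc([C@@]2(CCN(C)C(=O)OC(C)(C)C)C(=O)Cc3ncccc3C2)cc1OC | intermediate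
7 | tert-butyl N-{2-[(6R)-6-(3,4-dimethoxyphenyl)-7-hydrazinylidene-5,6,7,8-tetrahydroquinolin-6-yl]ethyl}-N-methylcarbamate (formed in the flask, not isolated) | COc1ccc([C@@]2(CCN(C)C(=O)OC(C)(C)C)C(=NN)Cc3ncccc3C2)cc1OC | intermediate
8 | 2-[(6S)-6-(3,4-dimethoxyphenyl)-5,6,7,8-tetrahydroquinolin-6-yl]-N-methylethan-1-amine (tortuosamine) | COc1ccc([C@@]2(CCNC)CCc3ncccc3C2)cc1OC | intermediate
9 | N-{2-[(6S)-6-(3,4-dimethoxyphenyl)-5,6,7,8-tetrahydroquinolin-6-yl]ethyl}-N-methylformamide | COc1ccc([C@@]2(CCN(C)C=O)CCc3ncccc3C2)cc1OC | target

**Step count and risks**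

Total step count: 4. Longest linear sequence: 4 steps (1 → 3 → 6 → 8 → 9).

Steps most likely to fail:

1. Step 2 (Proposed new method). What may go wrong: loss of enantioselectivity through a mixed enolate geometry or a loose ion pair in the alkylation, and consumption of leftover benzylic bromide by the palladium catalyst in the second stage. The fallback sets out from 3 and comes back at 6. It separates the two bond formations into known reactions and takes the enantiomer by resolution instead of catalysis. Ketone 3 is alkylated with 4 under achiral conditions (NaH, DMF, 0 °C) to the racemic tert-butyl N-[3-[(2-chloropyridin-3-yl)methyl]-3-(3,4-dimethoxyphenyl)-4-oxopentyl]-N-methylcarbamate F1, which is isolated. Intramolecular ketone α-arylation (Pd(OAc)2, XPhos, K3PO4, toluene, 90 °C) gives the racemic tert-butyl N-{2-[6-(3,4-dimethoxyphenyl)-7-oxo-5,6,7,8-tetrahydroquinolin-6-yl]ethyl}-N-methylcarbamate F2. The enantiomers of F2 are separated by preparative chromatography on a chiral stationary phase (supercritical CO2/MeOH), and the (6R) enantiomer is 6.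

2. Step 3. What may go wrong: incomplete hydrazone formation at the hindered, easily enolized ketone, azine formation, and partial cleavage of the aryl methyl ethers in hot alkali. The fallback sets out from 6 and comes back at 8. It removes the oxygen through the enol triflate instead of the hydrazone. Because C6 is quaternary, 6 can enolize only toward C8, so KN(SiMe3)2 and PhNTf2 (THF, −78 °C) should give one enol triflate, (6R)-6-{2-[(tert-butoxycarbonyl)(methyl)amino]ethyl}-6-(3,4-dimethoxyphenyl)-5,6-dihydroquinolin-7-yl trifluoromethanesulfonate F3. Palladium-catalysed formate reduction (Pd(OAc)2, PPh3, HCO2H, Bu3N, DMF, 60 °C) gives tert-butyl N-{2-[(6S)-6-(3,4-dimethoxyphenyl)-5,6-dihydroquinolin-6-yl]ethyl}-N-methylcarbamate F4. Hydrogenation (H2, Pd/C, EtOAc) saturates the C7=C8 bond to tert-butyl N-{2-[(6S)-6-(3,4-dimethoxyphenyl)-5,6,7,8-tetrahydroquinolin-6-yl]ethyl}-N-methylcarbamate F5. HCl in dioxane, then aqueous NaOH, gives 8.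

3. Step 1. What may go wrong: consumption of the electrophile by the base (ring closure of the bromoethyl carbamate to an oxazolidinone, elimination) together with over-alkylation at the benzylic carbon. The fallback sets out from 1 and comes back at 3. It builds the aminoethyl chain by the cyclopropyl imine route instead of a direct alkylation. Ketone 1 is cyclopropanated with 1,2-dibromoethane (50% aq NaOH, BnEt3NCl) to 1-[1-(3,4-dimethoxyphenyl)cyclopropyl]ethan-1-one F6. MeNH2 and Ti(OiPr)4 give the ketimine N-methyl-1-[1-(3,4-dimethoxyphenyl)cyclopropyl]ethan-1-imine F7. Catalytic NH4Cl at 130 °C effects the cyclopropyl imine (Cloke) rearrangement to 3-(3,4-dimethoxyphenyl)-1,2-dimethyl-4,5-dihydro-1H-pyrrole F8. Boc2O in THF/water with NaHCO3 traps the ring-opened amino ketone that is in equilibrium with the protonated enamine and gives 3.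

**Further compounds**

F1 | step 2 | racemic tert-butyl N-[3-[(2-chloropyridin-3-yl)methyl]-3-(3,4-dimethoxyphenyl)-4-oxopentyl]-N-methylcarbamate | COc1ccc(C(Cc2cccnc2Cl)(CCN(C)C(=O)OC(C)(C)C)C(C)=O)cc1OC
F2 | step 2 | racemic tert-butyl N-{2-[6-(3,4-dimethoxyphenyl)-7-oxo-5,6,7,8-tetrahydroquinolin-6-yl]ethyl}-N-methylcarbamate | COc1ccc(C2(CCN(C)C(=O)OC(C)(C)C)C(=O)Cc3ncccc3C2)cc1OC
F3 | step 3 | (6R)-6-{2-[(tert-butoxycarbonyl)(methyl)amino]ethyl}-6-(3,4-dimethoxyphenyl)-5,6-dihydroquinolin-7-yl trifluoromethanesulfonate | COc1ccc([C@@]2(CCN(C)C(=O)OC(C)(C)C)C(OS(=O)(=O)C(F)(F)F)=Cc3ncccc3C2)cc1OC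
F4 | step 3 | tert-butyl N-{2-[(6S)-6-(3,4-dimethoxyphenyl)-5,6-dihydroquinolin-6-yl]ethyl}-N-methylcarbamate | COc1ccc([C@@]2(CCN(C)C(=O)OC(C)(C)C)C=Cc3ncccc3C2)cc1OC
F5 | step 3 | tert-butyl N-{2-[(6S)-6-(3,4-dimethoxyphenyl)-5,6,7,8-tetrahydroquinolin-6-yl]ethyl}-N-methylcarbamate | COc1ccc([C@@]2(CCN(C)C(=O)OC(C)(C)C)CCc3ncccc3C2)cc1OC
F6 | step 1 | 1-[1-(3,4-dimethoxyphenyl)cyclopropyl]ethan-1-one | COc1ccc(C2(C(C)=O)CC2)cc1OC
F7 | step 1 | N-methyl-1-[1-(3,4-dimethoxyphenyl)cyclopropyl]ethan-1-imine | COc1ccc(C2(C(C)=NC)CC2)cc1OC
F8 | step 1 | 3-(3,4-dimethoxyphenyl)-1,2-dimethyl-4,5-dihydro-1H-pyrrole | COc1ccc(C2=C(C)N(C)CC2)cc1OC
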